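(The constants used here were drawn at random within sensible limits; the flask was simulated.)

You read these flasks at 4.0 min. In spring that is shorter than the half-life of substrate by the first step alone with reagent as charged, 5.7 min. So I expect the mono adduct still to be forming at the reading, and I compare the reaction time each set-up gives.

| setting | midnight | spring | summer | dusk |
|---|---|---|---|---|
| substrate | 0.16 M | 0.16 M | 0.16 M | 0.16 M (fed, over 2.00 min) |
| reagent | 0.168 M (fed, over 2.00 min) | 0.168 M | 0.168 M | 0.168 M |
| time | 4.0 min | 4.0 min |  | 4.0 min |
| remark | all but reagent at the start; reagent goes in evenly over 2.00 min, the run ends at 4.0 min | a closed flask charged with all of it at once and left for 4.0 min | a single well-mixed tank run continuously and read at steady state, 4.0 min in it on average | all but substrate at the start; substrate goes in evenly over 2.00 min, the run ends at 4.0 min |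

    substrate + reagent → mono adduct + by-product (k1 = 0.012 M⁻¹ s⁻¹)
    reagent + mono adduct → double product + by-product (k2 = 0.0048 M⁻¹ s⁻¹)
    reagent + double product → triple product + by-product (k3 = 0.011 M⁻¹ s⁻¹)
    reagent + triple product → tetra adduct + by-product (k4 = 2.2 × 10⁻⁴ M⁻¹ s⁻¹)
    mono adduct ⇌ isomer of the product (K5 = 1.8, k5 = 0.0017 s⁻¹)

- the set-up with the highest amount of mono adduct at the outlet or at the end, in percent of the substrate put in ("none" if the first two lie within 2 percentage points) (midnight / spring / summer / dusk / none)
- amount of mono adduct at the outlet or at the end, in percent of the substrate put in, midnight
- amount of mono adduct at the outlet or at the end, in percent of the substrate put in, spring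
- amount of mono adduct at the outlet or at the end, in percent of the substrate put in, summer
- amount of mono adduct at the outlet or at the end, in percent of the substrate put in, dusk

- the stated concentrations are those of everything mixed, before any reaction; amounts are the same in each set-up
- the feed brings no volume worth counting
- run time (midnight): 4.0 min

So count turnovers. Spring gives n = 0.484, where n, the turnover count (a Damköhler number), is the rate constant of the first step times the reagent charge times the time the partners spend together. The charges are nearly equal, so I take the share of substrate consumed as n over one plus n, which is 32.6 % in spring.

Mono adduct is lost at L = 0.150 min⁻¹, the second addition at charged reagent plus forward isomerisation. Made about evenly, it waits about half the time, so for spring I reckon a surviving share of 74.0 %. My spring figure is 24.1 %.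

Midnight looks nearly the same, with equal charges and the same reading. But its reagent arrives evenly over 2.00 min, so the average time together is 3.00 min. Its count falls to 0.363, and with survival 79.8 % I put midnight lower, at 21.2 %. Dusk feeds the other partner on the same schedule, so I give it the same count: 21.2 %.

The summer tank works at outlet strength. Its unreacted share u solves n times u squared plus u equals one, so u = 73.7 %, and dividing the consumed share by one plus L times the mean stay gives 16.4 %. My pick is spring.

The forecast gives 20.8 % for midnight, 24.2 % for spring, 17.7 % for summer and 21.1 % for dusk, and it names spring: “the all-at-once flask wins by giving the longest time with both reactants at full strength”. Its figures lie close to mine but are not the same.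

The simulation gives 21.3 % for midnight, 24.5 % for spring, 17.6 % for summer and 21.2 % for dusk, so the best set-up is spring.

Now leave spring unchanged but read it at 2.5 min. The count drops to 0.302, so the reckoning leaves 76.8 % of the substrate. With survival 82.9 %, it puts mono adduct at 19.2 %. That flask holds 76.7 % substrate and 19.4 % mono adduct.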